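Beside this flask stands a neighbour charged with 0.0029 M of spent carrier, and before I spend starting material on the next run I want to know which change pays: more salt, a higher solubility or faster dissolution.

starting material 0.48 M; salt in the second phase 1.44 M; spent carrier 4.8 mM; time 2.0 d; volume of the second phase over the first 2.0

- elm: doubling the solubility in step 4, all else as stated
- alder: doubling the amount of salt in the second phase, all else as stated
- maple: doubling the dissolution coefficient of step 4, all else as stated

    starting material + fresh carrier → product + spent carrier (k1 = 0.00328 L mol⁻¹ s⁻¹)
    spent carrier → spent catalyst (k2 = 8.96 × 10⁻⁶ s⁻¹)
    spent carrier + salt in the second phase ⇌ fresh carrier + spent salt in the second phase (K3 = 0.82, k3 = 0.00497 L mol⁻¹ s⁻¹)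
    crystals ⇌ product, rate k4*(cs4 - [product]) while solid is left; crystals form when [product] > cs4 (cs4 = 13 mM, k4 = 6.68 × 10⁻⁵ s⁻¹)

- product is meant together with its crystals
- in the second phase: salt in the second phase, spent salt in the second phase; everything else is in the first
- charges count per volume of the first phase; a concentration in a rate is the amount of a species over the volume of its own phase; every rate counts per litre of the first phase
- solid, in amounts per volume of the solution: crystals
- run time (flask): 2.0 d

1. amount of product and crystals together at 2.0 d, in percent of the starting material charged
2. concentration of product in solution at 12 h, in percent of saturation
3. the change that raises the amount of product and crystals together at 2.0 d, in percent of the starting material charged most ("none" if none brings more than 2 percentage points) (elm / alder / maple / none)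
4. amount of product and crystals together at 2.0 d, in percent of the starting material charged, after elm

The charged spent carrier is the whole catalyst. I call the first equation the product step, the second the loss step and the third the salt step. With the other concentrations as charged and the salt step taken forward alone, the half-lives are 0.054 h for spent carrier in the salt step and 0.12 h for fresh carrier in the product step, against 0.90 d in the loss step, so I treat the round as quasi-steady and divide rates.

Per carrier, the salt step runs forward at 0.00358 s⁻¹, with the salt at 0.720 M in its own phase. The product step runs at 0.00157 s⁻¹, and the way back of the salt step, at full conversion, at 0.00145 s⁻¹. The last two are close, so as starting material falls I let the way back stand in for the product step as the user of fresh carrier. I therefore hold fresh over spent carrier at r = 2.27, and I hold the salt at its charge although it is being used.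

Dividing the product-step rate by the loss-step rate removes time. In this reckoning the part of starting material left is exp(−Bz), pseudo-first-order in z, the share of catalyst lost. B is the catalyst budget, the forward salt step over the loss step at the start (400) times the catalyst charge over the starting-material charge: B = 3.99.

With that r I reckon spent carrier at 30.6 % of the live catalyst, so I estimate z at 37.7 % in 2.0 d and product with crystals at 77.8 %. In this reckoning doubling the salt doubles both B and r, which gives z = 24.4 % and 85.7 %, an estimated gain of 7.9 percentage points, more than the 2 points that counts. Solubility and the dissolution coefficient stand nowhere in B, r or z, so I keep 77.8 % after elm and after maple, and I choose alder.

The forecast, which parts from me on the choice and stands higher than my 77.8 %, gives 85 %, 530 % of saturation, none as best and 85 % after elm, with this ground: “doubling the salt adds under 2 points by my rough reckoning”. The simulation gives 75.6 %, 470 % of saturation, alder as best with 9.6 points (elm 0 points, maple 0 points), and 75.6 % after elm.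

At 20.0 d this flask holds 95.9 % of product with crystals, with spent catalyst at 99.7 % of the catalyst charged, where the budget B with the whole catalyst lost gives 98.2 % of product with crystals. The neighbour with 0.0029 M of spent carrier has the same salt and time, so I keep z and scale its budget with the charge to 2.41, which gives 59.7 %. That neighbour flask ends with spent catalyst at 39.9 % of its catalyst charged and 58.1 % of product with crystals.

The numbers were drawn at random within sensible limits, and the outcome is calculated.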